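## Retrosynthetic overview

1. Target ⇐ desilylation ⇐ 10-membered 1,3-diketone made by ring contraction (sulfur extrusion, new C2–C3 bond) of an 11-membered thialactone, itself closed by S-alkylation of a seco thiocarboxylate on a bromomethyl ketone.
2. Bromomethyl ketone (C1–C2) ⇐ terminal vinyl group; C13 acetoxymethyl ⇐ Stille coupling on the α-bromobutenolide.
3. C5–C6 bond and trans-epoxide ⇐ vinylogous aldol of the butenolide with an α-chloro-α-formyl thioester, then chlorohydrin closure.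
4. C7–C8 bond ⇐ Ni/Cr coupling of 3,4-dibromofuran-2(5H)-one with (S)-3-methylpent-4-enal; C8 ester ⇐ Steglich acylation.
5. Ring order: butenolide (bought) → epoxide → 11-membered thialactone → 10-membered carbocycle.

Locants C1–C15 are germacrane numbers of the target; the target is (4S,5R,6S,8S,10S). TBS = tert-butyldimethylsilyl; TMSE = 2-(trimethylsilyl)ethyl; Zb = (Z)-4-(TBS-oxy)-3-methylbut-2-enoyl.

Assumption: the carbon skeleton comes from four purchased compounds (the dibromobutene, the dibromofuranone, the methylfuranone and propanoyl chloride); every other atom-delivering species is listed as a reagent with its SMILES at its step.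

## Route

Step 1
Reactants: 1 (E)-1,4-dibromobut-2-ene
Product: 2 (R)-4-bromo-3-methylbut-1-ene
Conditions: MeMgBr, CuBr·SMe2 (1 mol%), Taniaphos (enantiomer giving the R bromide, 1.2 mol%), CH2Cl2, −75 °C
Reagents that add atoms: methylmagnesium bromide, C[Mg]Br
Why: copper-catalysed asymmetric allylic alkylation (SN2′) of the symmetric dibromide, in which the chiral ferrocenyl diphosphine on monovalent copper selects the alkene face and so sets the methyl-bearing centre (future C10).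

Step 2
Reactants: 2 (R)-4-bromo-3-methylbut-1-ene
Product: 4 (S)-3-methylpent-4-enal, via homoallyl Grignard reagent 3 (not isolated)
Conditions: Mg, THF, 0 °C; then DMF, −20 °C; aq. HCl
Reagents that add atoms: magnesium, [Mg] (held only in 3); N,N-dimethylformamide, CN(C)C=O
Why: Bouveault formylation of the Grignard reagent adds the aldehyde carbon (future C8), and the stereocentre is untouched because it is β to the new carbonyl and cannot epimerise.

Step 3
Reactants: 4 (S)-3-methylpent-4-enal; 5 3,4-dibromofuran-2(5H)-one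
Product: 6 3-bromo-4-[(1S,3S)-1-hydroxy-3-methylpent-4-en-1-yl]furan-2(5H)-one
Conditions: CrCl2 (3 equiv), Kishi-type chiral oxazoline–sulfonamide ligand (enantiomer giving the S alcohol, 3.3 equiv), Et3N, NiCl2 (5 mol%), THF, 0 °C → rt
Reagents that add atoms: none
Why: Nozaki–Hiyama–Kishi coupling in which zerovalent nickel inserts into the β-C–Br bond of 5 (the vinylogous acyl bromide, far more reactive than the α-C–Br bond), the vinyl group passes to trivalent chromium and adds only to the aldehyde, and the sulfonamide ligand on chromium sets the C8 carbinol centre (S).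

Step 4
Reactants: 7 4-methylfuran-2(5H)-one
Product: 10 (Z)-4-(TBS-oxy)-3-methylbut-2-enoic acid, via sodium hydroxy enoate 8 (not isolated), via bis-silylated ester 9 (not isolated)
Conditions: NaOH, MeOH/H2O, rt, evaporate; then TBSCl, imidazole, DMF, rt; then AcOH, THF/H2O, 0 °C
Reagents that add atoms: sodium hydroxide, [Na+].[OH-]; tert-butyldimethylsilyl chloride, CC(C)(C)[Si](C)(C)Cl
Why: saponification of the butenolide keeps the Z geometry that the ring imposes, silylation caps the primary alcohol so the acid cannot relactonise, and only the labile silyl ester is hydrolysed (lactone hydrolysis / silyl protection).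

Step 5
Reactants: 6 3-bromo-4-[(1S,3S)-1-hydroxy-3-methylpent-4-en-1-yl]furan-2(5H)-one; 10 (Z)-4-(TBS-oxy)-3-methylbut-2-enoic acid
Product: 11 (1S,3S)-1-(4-bromo-5-oxo-2,5-dihydrofuran-3-yl)-3-methylpent-4-en-1-yl (Z)-4-(TBS-oxy)-3-methylbut-2-enoate
Conditions: DIC, DMAP (10 mol%), CH2Cl2, 0 °C
Reagents that add atoms: none
Why: Steglich esterification of the secondary C8 alcohol, which forms no stereocentre and at 0 °C leaves the Z enoate geometry intact.

Step 6
Reactants: 12 propanoyl chloride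
Product: 13 S-TMSE propanethioate
Conditions: HSCH2CH2SiMe3, Et3N, CH2Cl2, 0 °C
Reagents that add atoms: 2-(trimethylsilyl)ethanethiol, C[Si](C)(C)CCS
Why: S-acylation of the thiol installs the sulfur that is later extruded, masked as a fluoride-labile thioester.

Step 7
Reactants: 13 S-TMSE propanethioate
Product: 14 S-TMSE 2-methyl-3-oxopropanethioate (racemic; mainly enol)
Conditions: LiN(iPr)2, THF, −78 °C; HCO2Et, −78 → 0 °C; aq. HCl
Reagents that add atoms: ethyl formate, CCOC=O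
Why: crossed Claisen condensation (formylation) of the thioester enolate with a non-enolisable formate gives the C3–C4–C5 1,3-dicarbonyl unit, with no fixed stereocentre yet.

Step 8
Reactants: 14 S-TMSE 2-methyl-3-oxopropanethioate
Product: 15 S-TMSE (2R)-2-chloro-2-methyl-3-oxopropanethioate
Conditions: NCS, Cu(OTf)2 (10 mol%), tBu-box ligand (enantiomer giving the R aldehyde, 11 mol%), CH2Cl2, −20 °C
Reagents that add atoms: N-chlorosuccinimide, O=C1CCC(=O)N1Cl
Why: Lewis-acid-catalysed enantioselective α-chlorination of a 1,3-dicarbonyl, in which the copper bis(oxazoline) complex binds the enol in a bidentate way and NCS attacks one face, setting the quaternary C4 centre (R), which has no α-hydrogen and cannot racemise.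

Step 9
Reactants: 11 (1S,3S)-1-(4-bromo-5-oxo-2,5-dihydrofuran-3-yl)-3-methylpent-4-en-1-yl (Z)-4-(TBS-oxy)-3-methylbut-2-enoate; 15 S-TMSE (2R)-2-chloro-2-methyl-3-oxopropanethioate
Product: 17 S-TMSE (2S,3R)-3-[(2S)-4-bromo-3-{(1S,3S)-3-methyl-1-(Zb-oxy)pent-4-en-1-yl}-5-oxo-2,5-dihydrofuran-2-yl]-2-methyloxirane-2-carbothioate, via chlorohydrin 16 (not isolated)
Conditions: quinidine- or quinine-derived squaramide (pseudoenantiomer giving the drawn chlorohydrin, 10 mol%), CH2Cl2, −30 °C; then K2CO3, MeCN, 0 °C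
Reagents that add atoms: none
Why: direct vinylogous aldol addition of the butenolide dienolate (γ-carbon, future C6) to the non-enolisable α-chloro aldehyde, where the bifunctional catalyst fixes the dienolate face and the 5,6-syn relation while chloride stands anti to the incoming nucleophile (Cornforth/polar Felkin–Anh) with the thioester held inside, and the C5 alkoxide then displaces chloride at C4 by intramolecular SN2 with inversion (second stage of a Darzens reaction) to give the trans-epoxide.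

Step 10
Reactants: 17 S-TMSE (2S,3R)-3-[(2S)-4-bromo-3-{(1S,3S)-3-methyl-1-(Zb-oxy)pent-4-en-1-yl}-5-oxo-2,5-dihydrofuran-2-yl]-2-methyloxirane-2-carbothioate
Product: 19 S-TMSE (2S,3R)-3-[(2S)-4-(acetoxymethyl)-3-{(1S,3S)-3-methyl-1-(Zb-oxy)pent-4-en-1-yl}-5-oxo-2,5-dihydrofuran-2-yl]-2-methyloxirane-2-carbothioate, via hydroxymethyl butenolide 18 (not isolated)
Conditions: Bu3SnCH2OH, Pd2(dba)3 (5 mol%), AsPh3 (20 mol%), DMF, 50 °C; then Ac2O, pyridine, 0 °C
Reagents that add atoms: (tributylstannyl)methanol, CCCC[Sn](CCCC)(CCCC)CO; acetic anhydride, CC(=O)OC(C)=O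
Why: Migita–Kosugi–Stille coupling at the α-bromobutenolide followed by acetylation installs C13 only after the dienolate chemistry (a 13-acetate would be expelled from the dienolate), and the copper-free zerovalent palladium conditions leave the thioester alone; no stereocentre is formed.

Step 11
Reactants: 19 S-TMSE (2S,3R)-3-[(2S)-4-(acetoxymethyl)-3-{(1S,3S)-3-methyl-1-(Zb-oxy)pent-4-en-1-yl}-5-oxo-2,5-dihydrofuran-2-yl]-2-methyloxirane-2-carbothioate
Product: 21 S-TMSE (2S,3R)-3-[(2S)-4-(acetoxymethyl)-3-{(1S,3S)-5-bromo-3-methyl-4-oxo-1-(Zb-oxy)pentyl}-5-oxo-2,5-dihydrofuran-2-yl]-2-methyloxirane-2-carbothioate, via bromohydrin 20 (not isolated)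
Conditions: NBS, THF/H2O (4:1), 0 °C; then IBX, DMSO, rt
Reagents that add atoms: N-bromosuccinimide, O=C1CCC(=O)N1Br; water, O
Why: Markovnikov bromohydrin formation on the only electron-rich alkene followed by IBX oxidation gives the bromomethyl ketone (C1–C2), and the carbinol centre of 20 is destroyed so its configuration does not matter.

Step 12
Reactants: 21 S-TMSE (2S,3R)-3-[(2S)-4-(acetoxymethyl)-3-{(1S,3S)-5-bromo-3-methyl-4-oxo-1-(Zb-oxy)pentyl}-5-oxo-2,5-dihydrofuran-2-yl]-2-methyloxirane-2-carbothioate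
Product: 24 (4S,5R,6S,8S,10S)-13-acetoxy-4,5-epoxy-1,3-dioxogermacr-7(11)-en-12,6-olid-8-yl (Z)-4-(TBS-oxy)-3-methylbut-2-enoate, via thiocarboxylate 22 (not isolated), via thialactone 23 (not isolated)
Conditions: tris(dimethylamino)sulfonium difluorotrimethylsilicate (TASF, 1.1 equiv), DMF, 0.5 mM (syringe pump), −20 → 0 °C; then LiBr, iPr2NEt, PPh3, 40 °C
Reagents that add atoms: none
Why: Proposed new method: fluoride unmasks the thiocarboxylate, which closes the 11-membered thialactone by S-alkylation of the bromomethyl ketone (known), and the new event is a ring-contracting sulfide contraction inside this medium ring, in which lithium-assisted soft enolisation at C2 (flanked by the C1 ketone and sulfur, by far the most acidic site, the thioester having no α-hydrogen) lets C2 attack the thioester carbonyl C3 across the ring (3-exo-trig) to an episulfide alkoxide from which PPh3 removes sulfur as Ph3P=S, leaving the 10-membered 1,3-diketonate with the new C2–C3 bond; the closest known reaction is the Eschenmoser sulfide contraction of acyclic S-(2-oxoalkyl) thioesters to 1,3-diketones, no stereocentre is formed, and C10 is shielded from epimerisation once it is part of the diketonate.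

Step 13
Reactants: 24 (4S,5R,6S,8S,10S)-13-acetoxy-4,5-epoxy-1,3-dioxogermacr-7(11)-en-12,6-olid-8-yl (Z)-4-(TBS-oxy)-3-methylbut-2-enoate
Product: 25 (4S,5R,6S,8S,10S)-13-acetoxy-4,5-epoxy-1,3-dioxogermacr-7(11)-en-12,6-olid-8-yl (Z)-4-hydroxy-3-methylbut-2-enoate (CNP0295642.1)
Conditions: HF·pyridine, pyridine/THF, 0 °C
Reagents that add atoms: none
Why: buffered, non-basic silyl ether cleavage frees the primary alcohol without lactonising the Z-hydroxy enoate or disturbing the epoxide, the 13-acetate or the 1,3-diketone.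

## Compound list

1 | (E)-1,4-dibromobut-2-ene | BrC/C=C/CBr | starting material
2 | (R)-4-bromo-3-methylbut-1-ene | BrC[C@H](C)C=C | intermediate
3 | [(2R)-2-methylbut-3-en-1-yl]magnesium bromide | Br[Mg]C[C@H](C)C=C | intermediate
4 | (S)-3-methylpent-4-enal | O=CC[C@H](C)C=C | intermediate
5 | 3,4-dibromofuran-2(5H)-one | O=C1OCC(Br)=C1Br | starting material
6 | 3-bromo-4-[(1S,3S)-1-hydroxy-3-methylpent-4-en-1-yl]furan-2(5H)-one | BrC1=C(COC1=O)[C@@H](O)C[C@H](C)C=C | intermediate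
7 | 4-methylfuran-2(5H)-one | CC1=CC(=O)OC1 | starting material
8 | sodium (Z)-4-hydroxy-3-methylbut-2-enoate | [Na+].[O-]C(=O)/C=C(/C)CO | intermediate
9 | TBS (Z)-4-(TBS-oxy)-3-methylbut-2-enoate | CC(C)(C)[Si](C)(C)OC(=O)/C=C(/C)CO[Si](C)(C)C(C)(C)C | intermediate
10 | (Z)-4-(TBS-oxy)-3-methylbut-2-enoic acid | OC(=O)/C=C(/C)CO[Si](C)(C)C(C)(C)C | intermediate
11 | (1S,3S)-1-(4-bromo-5-oxo-2,5-dihydrofuran-3-yl)-3-methylpent-4-en-1-yl (Z)-4-(TBS-oxy)-3-methylbut-2-enoate | BrC1=C(COC1=O)[C@@H](OC(=O)/C=C(/C)CO[Si](C)(C)C(C)(C)C)C[C@H](C)C=C | intermediate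
12 | propanoyl chloride | CCC(Cl)=O | starting material
13 | S-TMSE propanethioate | CCC(=O)SCC[Si](C)(C)C | intermediate
14 | S-TMSE 2-methyl-3-oxopropanethioate (racemic; mainly enol) | CC(C=O)C(=O)SCC[Si](C)(C)C | intermediate
15 | S-TMSE (2R)-2-chloro-2-methyl-3-oxopropanethioate | O=C(SCC[Si](C)(C)C)[C@](C=O)(C)Cl | intermediate
16 | S-TMSE (2R,3R)-3-[(2S)-4-bromo-3-{(1S,3S)-3-methyl-1-(Zb-oxy)pent-4-en-1-yl}-5-oxo-2,5-dihydrofuran-2-yl]-2-chloro-3-hydroxy-2-methylpropanethioate | C[Si](C)(C)CCSC(=O)[C@](C)(Cl)[C@H](O)[C@H]1OC(=O)C(Br)=C1[C@@H](OC(=O)/C=C(/C)CO[Si](C)(C)C(C)(C)C)C[C@H](C)C=C | intermediate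
17 | S-TMSE (2S,3R)-3-[(2S)-4-bromo-3-{(1S,3S)-3-methyl-1-(Zb-oxy)pent-4-en-1-yl}-5-oxo-2,5-dihydrofuran-2-yl]-2-methyloxirane-2-carbothioate | C[Si](C)(C)CCSC(=O)[C@@]1(C)O[C@@H]1[C@H]2OC(=O)C(Br)=C2[C@@H](OC(=O)/C=C(/C)CO[Si](C)(C)C(C)(C)C)C[C@H](C)C=C | intermediate
18 | 4-(hydroxymethyl) analogue of 17 (CH2OH in place of Br on the butenolide α-carbon; all centres as in 17) | C[Si](C)(C)CCSC(=O)[C@@]1(C)O[C@@H]1[C@H]2OC(=O)C(CO)=C2[C@@H](OC(=O)/C=C(/C)CO[Si](C)(C)C(C)(C)C)C[C@H](C)C=C | intermediate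
19 | S-TMSE (2S,3R)-3-[(2S)-4-(acetoxymethyl)-3-{(1S,3S)-3-methyl-1-(Zb-oxy)pent-4-en-1-yl}-5-oxo-2,5-dihydrofuran-2-yl]-2-methyloxirane-2-carbothioate | C[Si](C)(C)CCSC(=O)[C@@]1(C)O[C@@H]1[C@H]2OC(=O)C(COC(C)=O)=C2[C@@H](OC(=O)/C=C(/C)CO[Si](C)(C)C(C)(C)C)C[C@H](C)C=C | intermediate
20 | bromohydrin of 19: side chain (1S,3S)-5-bromo-4-hydroxy-3-methyl-1-(Zb-oxy)pentyl (both C4′ epimers) | C[Si](C)(C)CCSC(=O)[C@@]1(C)O[C@@H]1[C@H]2OC(=O)C(COC(C)=O)=C2[C@@H](OC(=O)/C=C(/C)CO[Si](C)(C)C(C)(C)C)C[C@H](C)C(O)CBr | intermediate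
21 | S-TMSE (2S,3R)-3-[(2S)-4-(acetoxymethyl)-3-{(1S,3S)-5-bromo-3-methyl-4-oxo-1-(Zb-oxy)pentyl}-5-oxo-2,5-dihydrofuran-2-yl]-2-methyloxirane-2-carbothioate | C[Si](C)(C)CCSC(=O)[C@@]1(C)O[C@@H]1[C@H]2OC(=O)C(COC(C)=O)=C2[C@@H](OC(=O)/C=C(/C)CO[Si](C)(C)C(C)(C)C)C[C@H](C)C(=O)CBr | intermediate
22 | thiocarboxylate anion of 21 (TMSE removed; all centres as in 21) | [S-]C(=O)[C@@]1(C)O[C@@H]1[C@H]2OC(=O)C(COC(C)=O)=C2[C@@H](OC(=O)/C=C(/C)CO[Si](C)(C)C(C)(C)C)C[C@H](C)C(=O)CBr | intermediate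
23 | 11-membered thialactone: ring of 24 with sulfur inserted between C2 and C3 (C3(=O)–S–C2H2–C1(=O)); all centres as in 24 | CC(=O)OCC1=C2[C@@H](OC(=O)/C=C(/C)CO[Si](C)(C)C(C)(C)C)C[C@H](C)C(=O)CSC(=O)[C@@]3(C)O[C@@H]3[C@H]2OC1=O | intermediate
24 | (4S,5R,6S,8S,10S)-13-acetoxy-4,5-epoxy-1,3-dioxogermacr-7(11)-en-12,6-olid-8-yl (Z)-4-(TBS-oxy)-3-methylbut-2-enoate | CC(=O)OCC1=C2[C@@H](OC(=O)/C=C(/C)CO[Si](C)(C)C(C)(C)C)C[C@H](C)C(=O)CC(=O)[C@@]3(C)O[C@@H]3[C@H]2OC1=O | intermediate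
25 | (4S,5R,6S,8S,10S)-13-acetoxy-4,5-epoxy-1,3-dioxogermacr-7(11)-en-12,6-olid-8-yl (Z)-4-hydroxy-3-methylbut-2-enoate (CNP0295642.1) | CC(=O)OCC1=C2[C@@H](OC(=O)/C=C(/C)CO)C[C@H](C)C(=O)CC(=O)[C@@]3(C)O[C@@H]3[C@H]2OC1=O | target

## Step count and risks

Total steps: 13. Longest linear sequence: 9 steps (1, 2, 3, 5, 9, 10, 11, 12, 13).

Three steps most likely to fail:

Step 12 (the proposed ring contraction). Risks are oligomerisation in the S-alkylation and base-induced damage at C6–H (loss of the 13-acetate or opening of the epoxide) during the contraction. Fallback with known chemistry, setting out from 19 and coming back at 24. Fukuyama reduction (Et3SiH, Pd/CaCO3 poisoned with Pb(OAc)2, acetone, rt) turns the thioester into the epoxy aldehyde (2S,3R)-3-[(2S)-4-(acetoxymethyl)-3-{(1S,3S)-3-methyl-1-(Zb-oxy)pent-4-en-1-yl}-5-oxo-2,5-dihydrofuran-2-yl]-2-methyloxirane-2-carbaldehyde F6. NBS in THF/H2O gives the bromohydrin aldehyde F7, and IBX then gives the bromomethyl ketone aldehyde F8. An intramolecular chromium Reformatsky reaction (CrCl2, LiI, THF, high dilution) joins C2 to C3 and closes the 10-membered ring as the 3-hydroxy-1-ketone macrocycle F9. Dess–Martin oxidation then gives the 1,3-diketone 24.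

Step 9 (vinylogous aldol and epoxide closure). Risks are the less acidic, more crowded nucleophile 11, facial control at the quaternary α-chloro aldehyde, and base sensitivity of the product at C6–H. The fallback changes the order of fragment union, setting out from 5 and 15 and coming back at 17. The same organocatalytic aldol is run on the dibromofuranone 5 itself, the substrate class for which it is documented, giving the dibromo chlorohydrin F3. K2CO3 then closes it to the dibromo epoxide S-TMSE (2S,3R)-3-[(2R)-3,4-dibromo-5-oxo-2,5-dihydrofuran-2-yl]-2-methyloxirane-2-carbothioate F4. Nozaki–Hiyama–Kishi coupling of F4 with 4 under the step 3 conditions gives the C8 alcohol F5, and Steglich esterification with 10 returns to 17.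

Step 3 (ligand-controlled Ni/Cr coupling). Risks are modest selectivity at C8 and competing reaction at the α-C–Br bond. The fallback sets C8 by reagent-controlled ketone reduction instead, setting out from 4 and 5 and coming back at 6. Ligand-free NiCl2/CrCl2 coupling gives the C8-epimeric alcohols 3-bromo-4-[(3S)-1-hydroxy-3-methylpent-4-en-1-yl]furan-2(5H)-one F1. Dess–Martin oxidation gives the ketone 3-bromo-4-[(3S)-3-methylpent-4-enoyl]furan-2(5H)-one F2. Corey–Bakshi–Shibata reduction ((R)-Me-CBS oxazaborolidine, BH3·SMe2, −40 °C) then delivers the S alcohol 6.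

Further compounds

F1 | step 3 | 3-bromo-4-[(3S)-1-hydroxy-3-methylpent-4-en-1-yl]furan-2(5H)-one (both C1′ epimers) | OC(C[C@H](C)C=C)C1=C(Br)C(=O)OC1
F2 | step 3 | 3-bromo-4-[(3S)-3-methylpent-4-enoyl]furan-2(5H)-one | O=C(C[C@H](C)C=C)C1=C(Br)C(=O)OC1
F3 | step 9 | S-TMSE (2R,3R)-2-chloro-3-[(2R)-3,4-dibromo-5-oxo-2,5-dihydrofuran-2-yl]-3-hydroxy-2-methylpropanethioate | C[Si](C)(C)CCSC(=O)[C@](C)(Cl)[C@H](O)[C@H]1OC(=O)C(Br)=C1Br
F4 | step 9 | S-TMSE (2S,3R)-3-[(2R)-3,4-dibromo-5-oxo-2,5-dihydrofuran-2-yl]-2-methyloxirane-2-carbothioate | C[Si](C)(C)CCSC(=O)[C@@]1(C)O[C@@H]1[C@H]2OC(=O)C(Br)=C2Br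
F5 | step 9 | S-TMSE (2S,3R)-3-[(2S)-4-bromo-3-{(1S,3S)-1-hydroxy-3-methylpent-4-en-1-yl}-5-oxo-2,5-dihydrofuran-2-yl]-2-methyloxirane-2-carbothioate | C[Si](C)(C)CCSC(=O)[C@@]1(C)O[C@@H]1[C@H]2OC(=O)C(Br)=C2[C@@H](O)C[C@H](C)C=C
F6 | step 12 | (2S,3R)-3-[(2S)-4-(acetoxymethyl)-3-{(1S,3S)-3-methyl-1-(Zb-oxy)pent-4-en-1-yl}-5-oxo-2,5-dihydrofuran-2-yl]-2-methyloxirane-2-carbaldehyde | O=C[C@@]1(C)O[C@@H]1[C@H]2OC(=O)C(COC(C)=O)=C2[C@@H](OC(=O)/C=C(/C)CO[Si](C)(C)C(C)(C)C)C[C@H](C)C=C
F7 | step 12 | bromohydrin of F6: side chain (1S,3S)-5-bromo-4-hydroxy-3-methyl-1-(Zb-oxy)pentyl (both C4′ epimers) | O=C[C@@]1(C)O[C@@H]1[C@H]2OC(=O)C(COC(C)=O)=C2[C@@H](OC(=O)/C=C(/C)CO[Si](C)(C)C(C)(C)C)C[C@H](C)C(O)CBr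
F8 | step 12 | (2S,3R)-3-[(2S)-4-(acetoxymethyl)-3-{(1S,3S)-5-bromo-3-methyl-4-oxo-1-(Zb-oxy)pentyl}-5-oxo-2,5-dihydrofuran-2-yl]-2-methyloxirane-2-carbaldehyde | O=C[C@@]1(C)O[C@@H]1[C@H]2OC(=O)C(COC(C)=O)=C2[C@@H](OC(=O)/C=C(/C)CO[Si](C)(C)C(C)(C)C)C[C@H](C)C(=O)CBr
F9 | step 12 | 3-hydroxy analogue of 24 (C3 carbinol in place of the C3 ketone; both C3 epimers; other centres as in 24) | CC(=O)OCC1=C2[C@@H](OC(=O)/C=C(/C)CO[Si](C)(C)C(C)(C)C)C[C@H](C)C(=O)CC(O)[C@@]3(C)O[C@@H]3[C@H]2OC1=O
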